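Readings and results come from a simulation with constants of no real substance, and the scatter is random.

- At early times the runs look like a plain coupling: target gained and starting material lost run roughly together, given the scatter.

| flask | starting material | coupling partner | second substrate | third substrate | temperature | remark | time |
|---|---|---|---|---|---|---|---|
| red | 0.40 M | 1.04 M | 0.16 M | 0.80 M | 14 °C | run made earlier |  |
| violet | 1.6 M | 1.04 M | 0.16 M | 0.80 M | 22 °C | run made earlier |  |
| spring | 0.80 M | 1.04 M | 0.160 M | 0.800 M | 25 °C |  | 15 min |
| noon | 0.80 M | 1.04 M | 0.160 M | 0.800 M | 10 °C |  | 15 min |

| run | time / min | target / % | starting material / % |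
|---|---|---|---|
| red | 2.50 | 3 | 91 |
| red | 4.00 | 12 | 86 |
| red | 8.00 | 20 | 79 |
| red | 15.0 | 30 | 72 |
| red | 30.0 | 34 | 70 |
| violet | 1.33 | 11 | 90 |
| violet | 2.50 | 14 | 92 |
| violet | 5.00 | 18 | 83 |
| violet | 10.0 | 22 | 81 |
| violet | 20.0 | 19 | 81 |

(readings scatter by 2 percentage points)

- a reading or a percentage of target counts all its forms, free or not

- the best flask by amount of target, in percent of the starting material charged; "all alike" if 1.5 percentage points covers them all (spring / noon / all alike)
- amount of target at the end, in percent of the starting material charged, spring
- amount of target at the end, in percent of the starting material charged, noon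

- I follow progress by the exposure. Violet's last reading gives 0.211; this is the exposure, minus the natural logarithm of the fraction of starting material left.
- On the fastest rung, the average exposure per minute in red is 0.0377 /min by 4.00 min. In violet it reads 0.0792 /min by 1.33 min, faster than in red, but violet differs from red in both temperature and charge.
- On the next rung, the progress stalls. Red's average by 30.0 min has sunk to 0.0119 /min, and violet reads 81 % at 10.0 min and 81 % at 20.0 min.
- On the slowest rung, I see no movement beyond the scatter in red or violet, with much starting material still present. Red's last reading gives an exposure of 0.357, higher than violet's.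
- My own reckoning: spring is hotter than violet, so I give it violet's exposure, which goes with about 19 % of target. Noon is colder than red, so I place it below red's 30 % at the same time. I name no winner.
- The forecast names noon, with 21 % for spring (17 % to 27 %) and 27 % for noon (20 % to 33 %), reading the plateaus as what “looks like a reversible, exothermic coupling”.
- The flasks give all alike: spring 21.2 %, noon 21.0 %.

    starting material + coupling partner ⇌ target (K = 3.00 /M, k = 0.00170 /M/s, Ea = 61.0 kJ/mol, ΔH = −2.00 kJ/mol)
    second substrate + coupling partner → second product (k = 0.0180 /M/s, Ea = 43.0 kJ/mol)
    third substrate + coupling partner → third product (k = 9.50 × 10⁻⁴ /M/s, Ea = 72.0 kJ/mol)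
    coupling partner → decomposed reagent (k = 0.00260 /s, Ea = 95.0 kJ/mol)
    coupling partner + target ⇌ idle adduct, settled at all times (K = 0.990 /M, ΔH = −77.0 kJ/mol)
    (constants at 25 °C)

- Spring and noon end at nearly equal exposures, 0.238 and 0.236, and violet's last reading gave 0.211. In noon, the largest single effect among those tried is the using up of coupling partner, though it is not the main reason: with coupling partner held, noon gives 34.7 % of target instead of 21.0 %. At 15.0 min, spring keeps 3.92 % of its coupling partner and noon 33.5 %. Noon, left until 25 min, reaches an exposure of 0.301 and 26.0 % of target.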